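The route rests on disconnecting the five-membered ring between the ring-fusion CH (C1) and the CH2 (C2) next to the C3 ketone. The key step exploits the 2-methylcyclopent-2-enone (C1–C5): its C3 carbonyl next to methyl-bearing C4 is the retron of a Rautenstrauch rearrangement. A gold-catalysed 1,2-acetoxy shift from C4 to C3 and ring closure of a tertiary 1-ethynyl-2-propenyl acetate builds the five-membered ring, the ketone and the C4=C5 double bond in one operation and sets C1. The precursor is a monocyclic all-cis cycloheptene carrying a 2-acetoxybut-3-yn-2-yl group on C5; its C5–C9 chain and C8 oxygen come from sugar-derived (S)-5-(hydroxymethyl)furan-2(5H)-one.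

Key step: step 11

Numbering used throughout (guaiane type): C1 ring-fusion CH; C2 ring CH2; C3 ketone; C4 methyl-bearing alkene carbon; C5 ring-fusion alkene carbon; C6 CH2; C7 CH bearing C11 (CMe2OAc); C8 CH–O2CEt; C9 CH2; C10 CH–CH3.

Remark: (S)-5-(hydroxymethyl)furan-2(5H)-one is taken as a commercial chiral starting material, and the carbinol centre C4 made in step 10 is carried as both epimers because it becomes trigonal in step 11.

Step 1
Reactants: 1 (S)-5-(hydroxymethyl)furan-2(5H)-one
Product: 2 [(2S)-5-oxo-2,5-dihydrofuran-2-yl]methyl 4-methylbenzenesulfonate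
Conditions: TsCl, pyridine, CH2Cl2, 0 °C
Reagents that add atoms: p-toluenesulfonyl chloride, Cc1ccc(cc1)S(=O)(=O)Cl
Why: O-sulfonylation of the primary alcohol activates C9 for later C–C coupling; no stereocentre is formed and the weak base should leave the C8 centre of the butenolide untouched.

Step 2
Reactants: 2 [(2S)-5-oxo-2,5-dihydrofuran-2-yl]methyl 4-methylbenzenesulfonate
Product: 3 [(2S,3S)-3-(2-hydroxypropan-2-yl)-5-oxooxolan-2-yl]methyl 4-methylbenzenesulfonate (trans lactone)
Conditions: i-PrOH (solvent), Ph2CO (0.2 equiv), hν (350 nm, Pyrex), Ar, 20 °C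
Reagents that add atoms: 2-propanol, CC(C)O
Why: benzophenone-sensitised radical conjugate addition (Giese type) of the 2-hydroxypropan-2-yl radical to the butenolide β-carbon C7 should occur anti to the C8 substituent, which sets C7 trans to CH2OTs in the lactone and therefore cis to the C8–O bond in the later carbocycle.

Step 3
Reactants: 3 [(2S,3S)-3-(2-hydroxypropan-2-yl)-5-oxooxolan-2-yl]methyl 4-methylbenzenesulfonate
Product: 4 [(2S,3S)-3-(2-acetoxypropan-2-yl)-5-oxooxolan-2-yl]methyl 4-methylbenzenesulfonate
Conditions: Ac2O, Sc(OTf)3 (2 mol%), MeCN, −20 °C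
Reagents that add atoms: acetic anhydride, CC(=O)OC(C)=O
Why: Lewis-acid-catalysed acylation should acetylate the hindered tertiary alcohol at low temperature before translactonisation can compete, installing the C11 acetate of the target; no stereocentre is touched.

Step 4
Reactants: 4 [(2S,3S)-3-(2-acetoxypropan-2-yl)-5-oxooxolan-2-yl]methyl 4-methylbenzenesulfonate
Product: 5 2-[(2R,3S)-2-(2-methylprop-2-en-1-yl)-5-oxooxolan-3-yl]propan-2-yl acetate
Conditions: [CH2=C(CH3)]2CuMgBr (from CH2=C(CH3)MgBr and CuBr·SMe2), THF, −40 to 0 °C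
Reagents that add atoms: isopropenylmagnesium bromide, CC(=C)[Mg]Br
Why: SN2 displacement of the primary tosylate by the alkenyl cuprate (organocuprate coupling) forms C9–C10, with lactone and tertiary acetate expected to be inert to the cuprate at low temperature; no stereocentre is formed.

Step 5
Reactants: 5 2-[(2R,3S)-2-(2-methylprop-2-en-1-yl)-5-oxooxolan-3-yl]propan-2-yl acetate
Product: 6 2-[(5S,6R)-6-hydroxy-8-methyl-3-oxonona-1,8-dien-5-yl]propan-2-yl acetate
Conditions: CH2=CHMgBr (1.1 equiv), THF, −78 °C; AcOH, −78 °C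
Reagents that add atoms: vinylmagnesium bromide, C=C[Mg]Br
Why: single Grignard addition to the γ-lactone carbonyl C5 should stop at the cyclic magnesium hemiketalate, which is stable at −78 °C and on protonation opens to the γ-hydroxy vinyl ketone (in equilibrium with its lactol), freeing the C8 hydroxyl; no stereocentre is formed.

Step 6
Reactants: 6 2-[(5S,6R)-6-hydroxy-8-methyl-3-oxonona-1,8-dien-5-yl]propan-2-yl acetate
Product: 7 (5S,6R)-5-(2-acetoxypropan-2-yl)-8-methyl-3-oxonona-1,8-dien-6-yl propanoate
Conditions: (EtCO)2O, pyridine, DMAP (cat.), CH2Cl2, 0 °C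
Reagents that add atoms: propanoic anhydride, CCC(=O)OC(=O)CC
Why: DMAP-catalysed acylation of the secondary alcohol of the open-chain tautomer installs the C8 propanoate of the target and removes the ring-chain equilibrium; no stereocentre is touched.

Step 7
Reactants: 7 (5S,6R)-5-(2-acetoxypropan-2-yl)-8-methyl-3-oxonona-1,8-dien-6-yl propanoate
Product: 8 (1R,7S)-7-(2-acetoxypropan-2-yl)-3-methyl-5-oxocyclohept-3-en-1-yl propanoate
Conditions: second-generation Hoveyda–Grubbs catalyst [RuCl2(=CH-C6H4-2-O-i-Pr)(1,3-dimesitylimidazolidin-2-ylidene)] (5 mol%), toluene (0.005 M), 80 °C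
Reagents that add atoms: none
Why: ring-closing olefin metathesis between the vinyl ketone and the 1,1-disubstituted alkene should close the seven-membered ring as the conjugated 3-methylcyclohept-2-enone (C1=C10) with loss of ethene; no stereocentre is formed.

Step 8
Reactants: 8 (1R,7S)-7-(2-acetoxypropan-2-yl)-3-methyl-5-oxocyclohept-3-en-1-yl propanoate
Product: 10 (1R,2S,6S)-2-(2-acetoxypropan-2-yl)-6-methyl-4-(trifluoromethylsulfonyloxy)cyclohept-4-en-1-yl propanoate, via triethylsilyl enol ether 9 (not isolated)
Conditions: (Ph3P)3RhCl (2 mol%), Et3SiH, toluene, 60 °C; then solvent exchange, CsF, PhNTf2, DME, 23 °C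
Reagents that add atoms: triethylsilane, CC[SiH](CC)CC; N-phenylbis(trifluoromethanesulfonimide), O=S(=O)(N(c1ccccc1)S(=O)(=O)C(F)(F)F)C(F)(F)F
Why: rhodium-catalysed 1,4-hydrosilylation should deliver hydride to C10 on the face opposite to the cis C7 and C8 substituents (substrate control, placing the C10 methyl cis to them) and give the regiodefined silyl enol ether, which fluoride converts into the enolate that PhNTf2 traps as the C5=C1 enol triflate.

Step 9
Reactants: 10 (1R,2S,6S)-2-(2-acetoxypropan-2-yl)-6-methyl-4-(trifluoromethylsulfonyloxy)cyclohept-4-en-1-yl propanoate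
Product: 12 (1R,2S,6S)-4-acetyl-2-(2-acetoxypropan-2-yl)-6-methylcyclohept-4-en-1-yl propanoate, via 1-ethoxyvinyl diene 11 (not isolated)
Conditions: CH2=C(OEt)SnBu3, Pd(PPh3)4 (5 mol%), LiCl, THF, 65 °C; then 1 M HCl (aq), THF, 0 to 20 °C
Reagents that add atoms: tributyl(1-ethoxyvinyl)stannane, CCCC[Sn](CCCC)(CCCC)C(=C)OCC; water, O
Why: Stille coupling (oxidative addition of zerovalent palladium to the enol triflate, transmetalation, reductive elimination) attaches the acetyl carbon C4 as its enol ether, and mild acid hydrolysis should unmask the methyl ketone without moving the C1=C5 double bond; no stereocentre is touched.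

Step 10
Reactants: 12 (1R,2S,6S)-4-acetyl-2-(2-acetoxypropan-2-yl)-6-methylcyclohept-4-en-1-yl propanoate
Product: 14 (1R,2S,6S)-4-(2-acetoxybut-3-yn-2-yl)-2-(2-acetoxypropan-2-yl)-6-methylcyclohept-4-en-1-yl propanoate (both epimers at the butynyl carbinol carbon), via bromomagnesium alkoxide 13 (not isolated)
Conditions: HC≡CMgBr (1.5 equiv), THF, −40 to −10 °C; then Ac2O, DMAP (cat.), −10 to 20 °C
Reagents that add atoms: ethynylmagnesium bromide, C#C[Mg]Br; acetic anhydride, CC(=O)OC(C)=O
Why: 1,2-addition of the alkynyl Grignard reagent to the enone carbonyl, which at low temperature is far more electrophilic than the two hindered esters, followed by O-acetylation of the tertiary alkoxide in the same flask should give the propargylic acetate; the new centre C4 forms without control and is erased in step 11.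

Step 11
Reactants: 14 (1R,2S,6S)-4-(2-acetoxybut-3-yn-2-yl)-2-(2-acetoxypropan-2-yl)-6-methylcyclohept-4-en-1-yl propanoate
Product: 16 (5S,6R,8S,8aR)-5-(2-acetoxypropan-2-yl)-3,8-dimethyl-2-oxo-1,2,4,5,6,7,8,8a-octahydroazulen-6-yl propanoate (target), via cyclopentadienyl acetate 15 (not isolated)
Conditions: Ph3PAuCl (5 mol%), AgSbF6 (5 mol%), MeCN, H2O (2 equiv), −20 to 20 °C
Reagents that add atoms: none
Why: Monovalent gold activates the terminal alkyne, the acetate carbonyl oxygen adds to the internal alkyne carbon C3 and the C4–O bond breaks (1,2-acyloxy shift), giving a gold-bound 2-acetoxypentadienyl cation spanning C2–C3–C4–C5–C1. Its gold-bearing terminus C2 then bonds to the alkene terminus C1, loss of the gold cation gives cyclopentadienyl acetate 15, and the water present hydrolyses the enol ester to the C3 ketone conjugated with C4=C5; the closest known reaction type is the Rautenstrauch rearrangement of 1-ethynyl-2-propenyl esters to cyclopent-2-enones, known with PdCl2(MeCN)2 and with cationic phosphine-gold catalysts, including 1-cycloalkenyl substrates. The five-membered ring closes by a Nazarov-like conrotatory 4π electrocyclisation of this cation, in ring-closure terms a 5-endo-trig bond formation between C2 and C1. The only new stereocentre, C1, is under substrate control: the C10 methyl, the C8 propanoate and the C7 CMe2OAc group all lie on one face of the cycloheptene, so C2 should bond to C1 on the open opposite face, placing H1 cis to the C10 methyl as in the target. The step needs 1,2- rather than 1,3-acyloxy migration, which the terminal alkyne secures, and a facial selectivity independent of the uncontrolled C4 configuration, which is expected because C4 becomes trigonal in the cation before the C1–C2 bond forms.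

Compound list
1 | (S)-5-(hydroxymethyl)furan-2(5H)-one | OC[C@H]1OC(=O)C=C1 | starting material
2 | [(2S)-5-oxo-2,5-dihydrofuran-2-yl]methyl 4-methylbenzenesulfonate | Cc1ccc(cc1)S(=O)(=O)OC[C@H]1OC(=O)C=C1 | intermediate
3 | [(2S,3S)-3-(2-hydroxypropan-2-yl)-5-oxooxolan-2-yl]methyl 4-methylbenzenesulfonate | O=C1C[C@H](C(C)(C)O)[C@@H](COS(=O)(=O)c2ccc(C)cc2)O1 | intermediate
4 | [(2S,3S)-3-(2-acetoxypropan-2-yl)-5-oxooxolan-2-yl]methyl 4-methylbenzenesulfonate | O=C1C[C@H](C(C)(C)OC(C)=O)[C@@H](COS(=O)(=O)c2ccc(C)cc2)O1 | intermediate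
5 | 2-[(2R,3S)-2-(2-methylprop-2-en-1-yl)-5-oxooxolan-3-yl]propan-2-yl acetate | O=C1C[C@H](C(C)(C)OC(C)=O)[C@@H](CC(C)=C)O1 | intermediate
6 | 2-[(5S,6R)-6-hydroxy-8-methyl-3-oxonona-1,8-dien-5-yl]propan-2-yl acetate | C=CC(=O)C[C@H](C(C)(C)OC(C)=O)[C@H](O)CC(C)=C | intermediate
7 | (5S,6R)-5-(2-acetoxypropan-2-yl)-8-methyl-3-oxonona-1,8-dien-6-yl propanoate | C=CC(=O)C[C@H](C(C)(C)OC(C)=O)[C@H](OC(=O)CC)CC(C)=C | intermediate
8 | (1R,7S)-7-(2-acetoxypropan-2-yl)-3-methyl-5-oxocyclohept-3-en-1-yl propanoate | O=C1C=C(C)C[C@@H](OC(=O)CC)[C@@H](C(C)(C)OC(C)=O)C1 | intermediate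
9 | (1R,2S,6S)-2-(2-acetoxypropan-2-yl)-6-methyl-4-(triethylsilyloxy)cyclohept-4-en-1-yl propanoate (triethylsilyl enol ether, not isolated) | CC[Si](CC)(CC)OC1=C[C@@H](C)C[C@@H](OC(=O)CC)[C@@H](C(C)(C)OC(C)=O)C1 | intermediate
10 | (1R,2S,6S)-2-(2-acetoxypropan-2-yl)-6-methyl-4-(trifluoromethylsulfonyloxy)cyclohept-4-en-1-yl propanoate | O=S(=O)(OC1=C[C@@H](C)C[C@@H](OC(=O)CC)[C@@H](C(C)(C)OC(C)=O)C1)C(F)(F)F | intermediate
11 | (1R,2S,6S)-2-(2-acetoxypropan-2-yl)-4-(1-ethoxyethenyl)-6-methylcyclohept-4-en-1-yl propanoate (1-ethoxyvinyl diene, not isolated) | CCOC(=C)C1=C[C@@H](C)C[C@@H](OC(=O)CC)[C@@H](C(C)(C)OC(C)=O)C1 | intermediate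
12 | (1R,2S,6S)-4-acetyl-2-(2-acetoxypropan-2-yl)-6-methylcyclohept-4-en-1-yl propanoate | CC(=O)C1=C[C@@H](C)C[C@@H](OC(=O)CC)[C@@H](C(C)(C)OC(C)=O)C1 | intermediate
13 | bromomagnesium alkoxide of (1R,2S,6S)-2-(2-acetoxypropan-2-yl)-4-(2-hydroxybut-3-yn-2-yl)-6-methylcyclohept-4-en-1-yl propanoate (both carbinol epimers, not isolated) | C#CC(C)(O[Mg]Br)C1=C[C@@H](C)C[C@@H](OC(=O)CC)[C@@H](C(C)(C)OC(C)=O)C1 | intermediate
14 | (1R,2S,6S)-4-(2-acetoxybut-3-yn-2-yl)-2-(2-acetoxypropan-2-yl)-6-methylcyclohept-4-en-1-yl propanoate (both epimers at the butynyl carbinol carbon) | C#CC(C)(OC(C)=O)C1=C[C@@H](C)C[C@@H](OC(=O)CC)[C@@H](C(C)(C)OC(C)=O)C1 | intermediate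
15 | (5S,6R,8S,8aS)-2-acetoxy-5-(2-acetoxypropan-2-yl)-3,8-dimethyl-4,5,6,7,8,8a-hexahydroazulen-6-yl propanoate (cyclopentadienyl acetate, not isolated) | CCC(=O)O[C@@H]1C[C@H](C)[C@H]2C=C(OC(C)=O)C(C)=C2C[C@@H]1C(C)(C)OC(C)=O | intermediate
16 | (5S,6R,8S,8aR)-5-(2-acetoxypropan-2-yl)-3,8-dimethyl-2-oxo-1,2,4,5,6,7,8,8a-octahydroazulen-6-yl propanoate | CCC(=O)O[C@@H]1C[C@H](C)[C@H]2CC(=O)C(C)=C2C[C@@H]1C(C)(C)OC(C)=O | target

Total step count: 11. Longest linear sequence: 11 steps (1 to 16).

The three steps most likely to fail: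

Step 11 (key step). The two C4 epimers of 14 may each relay their configuration to C1 if the ring closes anti to the departing acetate before the cation relaxes, so that part of the material bonds on the substituted face. The fallback sets out from 14 and gives up kinetic facial control. Unselective ring closure (the same rearrangement or its thermal PdCl2(MeCN)2/AcOH variant) should give the target together with its C1 epimer, (5S,6R,8S,8aS)-5-(2-acetoxypropan-2-yl)-3,8-dimethyl-2-oxo-1,2,4,5,6,7,8,8a-octahydroazulen-6-yl propanoate F1. Because C1–H is the γ-position of the enone, warming the mixture with DBU in toluene should equilibrate F1 through the extended dienolate. The epimer with C2 on the face opposite the three cis substituents is expected to be favoured, which returns the material to the route at 16.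

Step 8. Hydride may be delivered to the wrong face of C10, or carbonyl reduction may compete with conjugate reduction. The fallback sets out from 8 and replaces substrate control by catalyst control. Copper hydride generated from Cu(OAc)2, one enantiomer of the bisphosphine DTBM-SEGPHOS (the one matched to hydride delivery opposite the C7 and C8 substituents) and (EtO)2MeSiH in toluene should give (1R,2S,6S)-2-(2-acetoxypropan-2-yl)-4-[diethoxy(methyl)silyloxy]-6-methylcyclohept-4-en-1-yl propanoate F2. The same CsF/PhNTf2 treatment converts F2 into the enol triflate, returning to the route at 10.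

Step 4. Substitution by the alkenyl cuprate at the β-oxygenated, β-branched primary sulfonate may be slow, and attack of the organometallic on the lactone may then compete. The fallback sets out from 4 and forms the C9–C10 bond without a carbanionic reagent. Halide exchange (NaI, acetone, reflux) should give 2-[(2S,3S)-2-(iodomethyl)-5-oxooxolan-3-yl]propan-2-yl acetate F3. A nickel-catalysed reductive cross-electrophile coupling of F3 with 2-bromopropene (NiBr2(dme), 4,4'-di-tert-butyl-2,2'-bipyridine, Zn, DMA, 25 °C) then returns to the route at 5.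

Further compounds
F1 | step 11 | (5S,6R,8S,8aS)-5-(2-acetoxypropan-2-yl)-3,8-dimethyl-2-oxo-1,2,4,5,6,7,8,8a-octahydroazulen-6-yl propanoate (C1 epimer of 16) | CCC(=O)O[C@@H]1C[C@H](C)[C@@H]2CC(=O)C(C)=C2C[C@@H]1C(C)(C)OC(C)=O
F2 | step 8 | (1R,2S,6S)-2-(2-acetoxypropan-2-yl)-4-[diethoxy(methyl)silyloxy]-6-methylcyclohept-4-en-1-yl propanoate | CCO[Si](C)(OCC)OC1=C[C@@H](C)C[C@@H](OC(=O)CC)[C@@H](C(C)(C)OC(C)=O)C1
F3 | step 4 | 2-[(2S,3S)-2-(iodomethyl)-5-oxooxolan-3-yl]propan-2-yl acetate | O=C1C[C@H](C(C)(C)OC(C)=O)[C@@H](CI)O1
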